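# Proposed total synthesis of dicitrinone I (35)

Abbreviations in names: MOM = methoxymethyl, TBS = tert-butyldimethylsilyl, TMS = trimethylsilyl. "Isochroman" = 3,4-dihydro-1H-2-benzopyran, numbered C1, O2, C3, C4, C4a, C5–C8, C8a.

## The problem

Dicitrinone I (35) consists of two 3,4,5-trimethylisochroman units joined C7 to C7 through one methylene carbon. The right unit is a fully substituted aromatic 6,8-diol. The left unit has the same skeleton but is two oxidation levels higher at C1: a quinone methide (C1=C8a, C8=O, C6–OH), in effect a vinylogous acid. Both six-membered carbocycles are hexasubstituted, so nearly every substituent has to be placed by construction and not by late aromatic substitution. The four stereocentres form two identical trans (3R,4S) diads that lie too far apart, across the bridge, to influence each other. Within a diad C3 and C4 are adjacent, so C3 can direct C4 (alkylation next to a carbinol) or both can be bought together. Because the halves differ only at C1, any symmetric dimer would have to be desymmetrised by a selective oxidation next to a doubly benzylic bridge and free resorcinols. The quinone methide is electrophilic at C1 and will not survive hydride, base or nucleophilic solvents. The resorcinol rings are sensitive to oxidants and one-carbon electrophiles, and the benzylic ring ether to strong Lewis acids. The key step rests on the substitution pattern of the left carbocycle. C8a and C4a carry C1 and the C4–C3 chain, like the two carbons of a 2-alkynoate. C5, C6, C7 and C8 carry methyl, oxygen, the bridge and oxygen, like a 2-substituted 4-methyl 1,3-dioxygenated diene derived from a β-keto ester.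

## Retrosynthesis

**35 ⇒ 34.** The C1=C8a/C8=O unsaturation is taken back to a lactol hydroxyl at C1, and the four phenols to MOM ethers. The quinone methide is the anhydro form of a 1-hydroxyisochroman-6,8-diol, so dehydration and acetal hydrolysis can share one acidic step. The fragile group then appears only in the last flask. Lactol 34 is an ordinary protected intermediate. The forward step needs acid strong enough for four aryl MOM ethers in a medium that offers C1 no competing nucleophile.

**34 ⇒ 33 ⇒ 31 ⇒ 30.** The lactol comes from lactone 33 by one hydride, and 33 from the C1–O2 acyl bond of hydroxy ester 32, freed from silyl ether 31. C1 of the left half therefore enters at the carboxyl level and is never at the CH2 level of the right half, so the halves are distinguished by construction. The two phenols of 30 are capped as MOM ethers (31) before reduction. Free 6,8-phenoxides would turn the lactone into a vinylogous carbonate toward hydride, and a uniform tetra-MOM array lets one acid step finish the synthesis.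

**30 ⇒ 27 + 8 (key disconnection).** The bonds C4a–C5 and C8–C8a of the left ring are cut, giving diene 27 and ynoate 8. Attaching the side chain or the bridge to a preformed resorcylate would mean substitution at the last free positions of a crowded ring. The cycloaddition sets all six substituents in one operation, and the polarity of the partners fixes their order. Ynoate 8 carries the left diad complete, and 27 carries the whole right half. The forward reaction must deliver the regiochemistry and overcome congestion at both new bonds.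

**27 ⇒ 25 ⇒ 24 ⇒ 21 + 22.** Two enol silylations lead back to keto ester 24. The bond between the bridge carbon and C2 of the keto ester (the future left C7) is then cut to aldehyde 21 and methyl 3-oxopentanoate 22. A reductive Knoevenagel is preferred to alkylation with a 2,6-dialkoxybenzyl halide, which would ionise readily. The aldehyde cannot enolise, and 22 is commercial.

**21 ⇒ 20 ⇒ 19 ⇒ 17.** The formyl carbon is removed from C7, the only aromatic C–H of 17, which lies between two directing oxygens. Methyl ethers are needed up to this point because the ring-forming step is acidic. They are exchanged for MOM groups at the aldehyde stage, where the flanking carbonyl lets BBr3 cleave both ethers at low temperature.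

**17 ⇒ 15.** C1 is excised, cutting C1–C8a and C1–O2 (oxa-Pictet–Spengler). The only free ortho position of 15 is activated ortho and para by the two methoxy groups, so no regiochemical question arises.

**15 ⇒ 13 ⇒ 10 + 11.** The aryl–C4 bond is cut to aryl bromide 10 and (2S,3S)-epoxide 11. Opening with inversion sets C4 as S. A trans-epoxide, however, gives the erythro alcohol 13, which would close to a cis-3,4-dimethyl ring. The carbinol is therefore inverted (13 ⇒ 15) to reach the threo (2R,3S) alcohol. The cis-epoxide would give the threo relation directly, but only as a racemate. Making the right half by a second benzannulation with 8 was considered and set aside, because it lengthens the longest linear sequence and doubles the demand for 8.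

**10 ⇒ 9.** The C5 methyl is traced to the formyl group of commercial aldehyde 9, which already has bromine and both oxygens in the right places.

**8 ⇒ 6 ⇒ 5 ⇒ 4 ⇒ 3 ⇒ 1.** The alkyne–carboxyl bond and then the alkyne itself are cut back to aldehyde 5 (one-carbon homologation through dibromoalkene 6). Aldehyde 5 comes from ester 4, and its anti diad from Fráter–Seebach methylation of ethyl (R)-3-hydroxybutanoate 1. The (2R,3R) centres of 3 become (4S,5R) in 8 only through a change of substituent priorities at the methyl-bearing carbon, and they map onto (4S,3R) of the target.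

## Roads not taken

**Alternative 1:** Both C3–C4 bonds are cut. A bridged bis(secondary benzylic boronic ester) A2 would be homologated twice with an enantioenriched, diamine-bound lithiated ethyl carbenoid to the bis(3-arylbutan-2-yl boronate) A1. Merits: both diads arise in one flask under reagent control, either antipode is accessible, and a double reaction on a symmetric substrate amplifies enantiopurity. Weak points for this target:
- A2 already needs two benzylic stereocentres set enantioselectively.
- Each boron sits next to an ortho-methyl group, which slows ate-complex formation and 1,2-migration.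
- After oxidation and ring closure the product is the symmetric bis(isochroman) as its tetramethyl ether. Exactly one of two equivalent C1 positions then has to be oxidised by two levels, next to the doubly benzylic bridge, and four methyl ethers removed in the presence of, or just before, the quinone methide.

Comparison: this road reaches the full carbon skeleton in fewer operations and does not depend on the chiral pool. The chosen plan sets against that the built-in distinction of the halves, no late oxidation, and protecting groups that come off under the conditions that form the quinone methide.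

**Alternative 2:** Both C1–O2 and both C1–C8a bonds are cut. The bridged bis(aryl carbinol) A4 would take up two one-carbon units at the aldehyde level in a double oxa-Pictet–Spengler to give the bis(isochroman diol) A3. Merits: four bonds and two rings in one step, no protecting groups, and unambiguous regiochemistry because each ring has one free position. It is the shortest of the four plans. Weak points:
- A3 is C2-symmetric and both halves sit at the CH2 level. Compound 35 then requires removal of hydride from one of two identical benzylic ether carbons with four free phenols and the bridge methylene present. The best outcome is a statistical mixture with over-oxidation.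
- A4 needs the same stereochemical work as the right half here, done twice.

Comparison: if a selective mono-oxidation existed, this road would be clearly superior in step count. The chosen plan offers certainty about the oxidation pattern, since the left C1 is introduced as a carboxyl carbon and only reduced.

**Alternative 3:** Both C4–C4a bonds are cut. The bis(arylzinc) reagent A6 would be coupled twice with a racemic α-bromo ketone under a chiral nickel catalyst to give bis(ketone) A5. Merits: catalytic asymmetric induction from a cheap racemic electrophile, in two directions. Weak points: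
- Each carbon–zinc bond is flanked by an ortho-methyl group, a known burden on rate and selectivity in such couplings.
- The new centres are benzylic and α to a ketone, so they can epimerise by enolisation.
- C3 would then have to be set by a threo-selective reduction, twice, under substrate control.
- The sequence ends at the same symmetric, methyl-protected intermediate as alternative 1, with the same oxidation and deprotection problems.

Comparison: this road uses less stoichiometric chiral material and is more modern in its stereocontrol. The chosen plan takes both diads from building blocks of secure configuration and needs no later stereoselective event.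

Key step: step 16

Assumption: the 6-hydroxy-8-oxo form drawn for 35 and its 8-hydroxy-6-oxo form are prototropic tautomers of one compound; the route delivers that compound and the drawn tautomer is used throughout.

## Route

Step 1
Reactants: 1 ethyl (3R)-3-hydroxybutanoate
Product: 3 ethyl (2R,3R)-3-hydroxy-2-methylbutanoate, via dilithium alkoxide enolate 2 (not isolated)
Conditions: LiN(i-Pr)2 (2.2 equiv), THF, –50 → –20 °C; then MeI, DMPU, –78 → –10 °C
Reagents that add atoms: iodomethane, CI
Why: Fráter–Seebach alkylation; the chelated dilithium alkoxide enolate is methylated on the face away from the C3 methyl group, which gives the anti (2R,3R) diad while C3 is untouched.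

Step 2
Reactants: 3 ethyl (2R,3R)-3-hydroxy-2-methylbutanoate
Product: 4 ethyl (2R,3R)-3-(tert-butyldimethylsilyloxy)-2-methylbutanoate
Conditions: TBSCl, imidazole, DMF, rt
Reagents that add atoms: tert-butyldimethylsilyl chloride, CC(C)(C)[Si](C)(C)Cl
Why: Standard imidazole-mediated silylation of a secondary alcohol; the silyl ether tolerates the organolithium, hydride and thermal steps ahead and is removed later by fluoride.

Step 3
Reactants: 4 ethyl (2R,3R)-3-(tert-butyldimethylsilyloxy)-2-methylbutanoate
Product: 5 (2R,3R)-3-(tert-butyldimethylsilyloxy)-2-methylbutanal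
Conditions: i-Bu2AlH (1.1 equiv), CH2Cl2, –78 °C
Reagents that add atoms: none
Why: Partial reduction of an ester to the aldehyde through an aluminium hemiacetal that is stable at –78 °C, routine for β-silyloxy α-methyl esters; cold neutral work-up and direct use should protect the α-centre.

Step 4
Reactants: 5 (2R,3R)-3-(tert-butyldimethylsilyloxy)-2-methylbutanal
Product: 6 tert-butyl{[(2R,3S)-5,5-dibromo-3-methylpent-4-en-2-yl]oxy}dimethylsilane
Conditions: CBr4, PPh3, Et3N, CH2Cl2, 0 °C
Reagents that add atoms: carbon tetrabromide, BrC(Br)(Br)Br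
Why: Corey–Fuchs dibromo-olefination (Wittig reaction of Ph3P=CBr2); the amine buffer keeps the medium non-acidic so the α-centre and the silyl ether should be preserved.

Step 5
Reactants: 6 tert-butyl{[(2R,3S)-5,5-dibromo-3-methylpent-4-en-2-yl]oxy}dimethylsilane
Product: 8 methyl (4S,5R)-5-(tert-butyldimethylsilyloxy)-4-methylhex-2-ynoate, via lithium acetylide 7 (not isolated)
Conditions: n-BuLi (2.1 equiv), THF, –78 °C; then ClCO2Me, –78 → 0 °C
Reagents that add atoms: methyl chloroformate, COC(=O)Cl
Why: Second stage of the Corey–Fuchs sequence: bromine–lithium exchange, Fritsch–Buttenberg–Wiechell rearrangement and deprotonation give the acetylide, which is acylated by the chloroformate; the propargylic centre is not deprotonated at –78 °C.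

Step 6
Reactants: 9 2-bromo-4,6-dimethoxybenzaldehyde
Product: 10 1-bromo-3,5-dimethoxy-2-methylbenzene
Conditions: Et3SiH, CF3CO2H, CH2Cl2, 0 °C → rt
Reagents that add atoms: none
Why: Ionic hydrogenation of an electron-rich benzaldehyde: two hydride transfers from the silane, the second to a benzylic cation stabilised by the ortho and para methoxy groups; the aryl bromide is inert.

Step 7
Reactants: 10 1-bromo-3,5-dimethoxy-2-methylbenzene; 11 (2S,3S)-2,3-dimethyloxirane
Product: 13 (2S,3S)-3-(3,5-dimethoxy-2-methylphenyl)butan-2-ol, via aryllithium 12 (not isolated)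
Conditions: n-BuLi, THF, –78 °C; then 11, BF3·OEt2, –78 °C
Reagents that add atoms: none
Why: Bromine–lithium exchange followed by BF3-assisted SN2 opening of the epoxide; attack inverts the carbon that becomes C4 (S) and, because 11 is C2-symmetric, either carbon gives the same erythro alcohol.

Step 8
Reactants: 13 (2S,3S)-3-(3,5-dimethoxy-2-methylphenyl)butan-2-ol
Product: 15 (2R,3S)-3-(3,5-dimethoxy-2-methylphenyl)butan-2-ol, via inverted 4-nitrobenzoate 14 (not isolated)
Conditions: PPh3, DIAD, 4-O2NC6H4CO2H, THF, 0 °C → rt; then MeOH, K2CO3, rt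
Reagents that add atoms: 4-nitrobenzoic acid, OC(=O)c1ccc(cc1)[N+](=O)[O-]
Why: Mitsunobu inversion (SN2 displacement of the oxyphosphonium by the acidic carboxylate) followed by methanolysis in the same flask; this turns the erythro into the threo alcohol required for the trans-3,4-dimethyl ring, and the benzylic centre is not involved.

Step 9
Reactants: 15 (2R,3S)-3-(3,5-dimethoxy-2-methylphenyl)butan-2-ol
Product: 17 (3R,4S)-6,8-dimethoxy-3,4,5-trimethylisochroman, via methoxymethyl ether 16 (not isolated)
Conditions: CH2(OMe)2 (1.5 equiv), BF3·OEt2, CH2Cl2, 0 °C → rt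
Reagents that add atoms: dimethoxymethane, COCOC
Why: Oxa-Pictet–Spengler cyclisation: acetal exchange gives 16, whose oxocarbenium ion attacks the only free ortho carbon, activated ortho and para by the methoxy groups; limiting the acetal should suppress intermolecular arylmethylation and no stereocentre is touched.

Step 10
Reactants: 17 (3R,4S)-6,8-dimethoxy-3,4,5-trimethylisochroman
Product: 19 (3R,4S)-6,8-dimethoxy-3,4,5-trimethylisochroman-7-carbaldehyde, via 7-lithioisochroman 18 (not isolated)
Conditions: n-BuLi, TMEDA, THF, 0 °C; then DMF, 0 °C → rt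
Reagents that add atoms: N,N-dimethylformamide, CN(C)C=O
Why: Directed ortho-metalation at the single aromatic C–H, flanked by two methoxy groups and therefore the kinetically most acidic site, then formylation with DMF.

Step 11
Reactants: 19 (3R,4S)-6,8-dimethoxy-3,4,5-trimethylisochroman-7-carbaldehyde
Product: 20 (3R,4S)-6,8-dihydroxy-3,4,5-trimethylisochroman-7-carbaldehyde
Conditions: BBr3 (2.5 equiv), CH2Cl2, –78 → 0 °C
Reagents that add atoms: none
Why: Carbonyl-assisted ether cleavage: boron chelated between the formyl oxygen and each flanking methoxy group should dealkylate both at low temperature, faster than attack on the benzylic ring ether.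

Step 12
Reactants: 20 (3R,4S)-6,8-dihydroxy-3,4,5-trimethylisochroman-7-carbaldehyde
Product: 21 (3R,4S)-6,8-bis(methoxymethoxy)-3,4,5-trimethylisochroman-7-carbaldehyde
Conditions: NaH, MeOCH2Cl, DMF, 0 °C → rt
Reagents that add atoms: chloromethyl methyl ether, COCCl
Why: O-Alkylation of the bis-phenoxide (Williamson type); full deprotonation breaks the hydrogen bonds to the formyl group, and the aldehyde has no enolisable position.

Step 13
Reactants: 21 (3R,4S)-6,8-bis(methoxymethoxy)-3,4,5-trimethylisochroman-7-carbaldehyde; 22 methyl 3-oxopentanoate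
Product: 24 methyl 2-{[(3R,4S)-6,8-bis(methoxymethoxy)-3,4,5-trimethylisochroman-7-yl]methyl}-3-oxopentanoate, via alkylidene keto ester 23 (not isolated)
Conditions: piperidine, AcOH (cat.), toluene, 4 Å MS, 80 °C; then Hantzsch ester, 80 °C
Reagents that add atoms: none
Why: Reductive Knoevenagel: amine-catalysed condensation gives the doubly activated alkene 23, which accepts hydride from the Hantzsch ester at the β-carbon; the buffered medium is compatible with aryl MOM ethers, and the new C2 centre is lost again in the next step.

Step 14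
Reactants: 24 methyl 2-{[(3R,4S)-6,8-bis(methoxymethoxy)-3,4,5-trimethylisochroman-7-yl]methyl}-3-oxopentanoate
Product: 25 methyl 2-{[(3R,4S)-6,8-bis(methoxymethoxy)-3,4,5-trimethylisochroman-7-yl]methyl}-3-(trimethylsilyloxy)pent-2-enoate
Conditions: Me3SiCl, Et3N, toluene, rt
Reagents that add atoms: chlorotrimethylsilane, C[Si](C)(C)Cl
Why: Soft enolisation and O-silylation of a 2-substituted β-keto ester to the conjugated silyl enol ether, the established first stage of 1,3-bis(silyloxy)diene synthesis.

Step 15
Reactants: 25 methyl 2-{[(3R,4S)-6,8-bis(methoxymethoxy)-3,4,5-trimethylisochroman-7-yl]methyl}-3-(trimethylsilyloxy)pent-2-enoate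
Product: 27 (3Z)-1-methoxy-1,3-bis(trimethylsilyloxy)penta-1,3-diene bearing the [(3R,4S)-6,8-bis(methoxymethoxy)-3,4,5-trimethylisochroman-7-yl]methyl group at C2, via lithium dienolate 26 (not isolated)
Conditions: LiN(i-Pr)2, THF, –78 °C; then Me3SiCl, –78 → 0 °C
Reagents that add atoms: chlorotrimethylsilane, C[Si](C)(C)Cl
Why: γ-Deprotonation of the β-silyloxy enoate and O-silylation of the ester dienolate (Chan-type diene synthesis); allylic strain against the C2 substituent should place the C4 methyl outward (3Z), the geometry that can reach an s-cis conformation.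

Step 16
Reactants: 27 (3Z)-1-methoxy-1,3-bis(trimethylsilyloxy)penta-1,3-diene bearing the isochroman-7-ylmethyl group at C2; 8 methyl (4S,5R)-5-(tert-butyldimethylsilyloxy)-4-methylhex-2-ynoate
Product: 30 methyl 3-{[(3R,4S)-6,8-bis(methoxymethoxy)-3,4,5-trimethylisochroman-7-yl]methyl}-6-[(2S,3R)-3-(tert-butyldimethylsilyloxy)butan-2-yl]-2,4-dihydroxy-5-methylbenzoate, via cyclohexadiene cycloadduct 28 (not isolated), via aryl bis(trimethylsilyl) ether 29 (not isolated)
Conditions: 8 (2 equiv), toluene, 120 °C, sealed tube; then MeOH, K2CO3 (cat.), 0 °C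
Reagents that add atoms: none
Why: A normal-demand Diels–Alder reaction of the electron-rich diene 27 with ynoate 8, concerted but strongly asynchronous (in the limit a vinylogous Mukaiyama–Michael addition followed by closure of the allenolate onto the silyl oxocarbenium carbon), gives 1,4-cyclohexadiene 28. Cycloadduct 28 aromatises by 1,4-loss of methanol from the mixed ketal carbon and the ring C–H to give 29, and methanolysis of the two aryl silyl ethers gives 30. The closest known reaction type is the cycloaddition–aromatisation of Chan- and Danishefsky-type silyloxy dienes with acetylenic esters to resorcylates. The one ring formed, the left carbocycle, closes by [4+2] cycloaddition, which makes C4a–C5 and C8–C8a (isochroman numbering) in the same operation. No stereocentre is created: the two sp3 ring carbons of 28 vanish on aromatisation, and both diads are spectators under neutral thermal conditions, since the propargylic C–H of 8 does not epimerise without base. The step needs regiocontrol, which the polarity of both partners supplies: the methyl-bearing terminus of 27 has the largest HOMO coefficient and bonds to the β-carbon of 8, so the ester ends up next to the oxygen from the ketene acetal and the side chain next to the ring methyl. It also needs a reactive s-cis diene, which the C2 substituent favours by destabilising the s-trans form and by holding the C4 methyl outward. Methanol and not silanol is lost on aromatisation, because silicon stays on the oxygen that becomes the phenol, so both oxygens are retained.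

Step 17
Reactants: 30 methyl 3-{[(3R,4S)-6,8-bis(methoxymethoxy)-3,4,5-trimethylisochroman-7-yl]methyl}-6-[(2S,3R)-3-(tert-butyldimethylsilyloxy)butan-2-yl]-2,4-dihydroxy-5-methylbenzoate
Product: 31 methyl 3-{[(3R,4S)-6,8-bis(methoxymethoxy)-3,4,5-trimethylisochroman-7-yl]methyl}-6-[(2S,3R)-3-(tert-butyldimethylsilyloxy)butan-2-yl]-2,4-bis(methoxymethoxy)-5-methylbenzoate
Conditions: NaH, MeOCH2Cl, DMF, 0 °C → rt
Reagents that add atoms: chloromethyl methyl ether, COCCl
Why: O-Alkylation of both hindered phenoxides with the small MOM chloride; it removes the acidic protons and the phenoxide deactivation before lactonisation and hydride reduction, and makes all four phenol protecting groups the same.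

Step 18
Reactants: 31 methyl 3-{[(3R,4S)-6,8-bis(methoxymethoxy)-3,4,5-trimethylisochroman-7-yl]methyl}-6-[(2S,3R)-3-(tert-butyldimethylsilyloxy)butan-2-yl]-2,4-bis(methoxymethoxy)-5-methylbenzoate
Product: 33 (3R,4S)-7-{[(3R,4S)-6,8-bis(methoxymethoxy)-3,4,5-trimethylisochroman-7-yl]methyl}-6,8-bis(methoxymethoxy)-3,4,5-trimethylisochroman-1-one, via hydroxy ester 32 (not isolated)
Conditions: Bu4NF, THF, 0 → 45 °C
Reagents that add atoms: none
Why: Fluoride cleaves the secondary silyl ether and the resulting alkoxide closes the six-membered lactone by acyl substitution on the neighbouring methyl ester; the carbinol oxygen is the nucleophile, so C3 keeps its configuration.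

Step 19
Reactants: 33 (3R,4S)-7-{[(3R,4S)-6,8-bis(methoxymethoxy)-3,4,5-trimethylisochroman-7-yl]methyl}-6,8-bis(methoxymethoxy)-3,4,5-trimethylisochroman-1-one
Product: 34 (3R,4S)-7-{[(3R,4S)-6,8-bis(methoxymethoxy)-3,4,5-trimethylisochroman-7-yl]methyl}-6,8-bis(methoxymethoxy)-3,4,5-trimethylisochroman-1-ol (both C1 epimers)
Conditions: i-Bu2AlH (1.3 equiv), CH2Cl2, –78 °C
Reagents that add atoms: none
Why: Partial reduction of an aryl lactone to the lactol; the cyclic aluminium hemiacetal is stable at –78 °C, and with all phenols capped no hydride is spent on acidic protons.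

Step 20
Reactants: 34 (3R,4S)-7-{[(3R,4S)-6,8-bis(methoxymethoxy)-3,4,5-trimethylisochroman-7-yl]methyl}-6,8-bis(methoxymethoxy)-3,4,5-trimethylisochroman-1-ol
Product: 35 dicitrinone I
Conditions: HCl (3 M aq.), THF, 40 °C
Reagents that add atoms: none
Why: Acid hydrolysis of the four MOM acetals and ionisation of the lactol to the 2-benzopyrylium ion, which loses a phenolic proton to give the quinone methide, as in the citrinin hydrate–citrinin equilibrium; every aromatic position is substituted, so the formaldehyde released has no ring carbon to attack, and no stereocentre is involved.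

## Compound list

1 | ethyl (3R)-3-hydroxybutanoate | C[C@@H](O)CC(=O)OCC | starting material
2 | dilithium alkoxide enolate of 1 | C[C@@H](O[Li])C=C(O[Li])OCC | intermediate
3 | ethyl (2R,3R)-3-hydroxy-2-methylbutanoate | C[C@@H](O)[C@@H](C)C(=O)OCC | intermediate
4 | ethyl (2R,3R)-3-(tert-butyldimethylsilyloxy)-2-methylbutanoate | C[C@@H](O[Si](C)(C)C(C)(C)C)[C@@H](C)C(=O)OCC | intermediate
5 | (2R,3R)-3-(tert-butyldimethylsilyloxy)-2-methylbutanal | C[C@@H](O[Si](C)(C)C(C)(C)C)[C@@H](C)C=O | intermediate
6 | tert-butyl{[(2R,3S)-5,5-dibromo-3-methylpent-4-en-2-yl]oxy}dimethylsilane | C[C@@H](O[Si](C)(C)C(C)(C)C)[C@@H](C)C=C(Br)Br | intermediate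
7 | [(3S,4R)-4-(tert-butyldimethylsilyloxy)-3-methylpent-1-yn-1-yl]lithium | C[C@@H](O[Si](C)(C)C(C)(C)C)[C@@H](C)C#C[Li] | intermediate
8 | methyl (4S,5R)-5-(tert-butyldimethylsilyloxy)-4-methylhex-2-ynoate | COC(=O)C#C[C@H](C)[C@@H](C)O[Si](C)(C)C(C)(C)C | intermediate
9 | 2-bromo-4,6-dimethoxybenzaldehyde | COc1cc(OC)c(C=O)c(Br)c1 | starting material
10 | 1-bromo-3,5-dimethoxy-2-methylbenzene | COc1cc(OC)c(C)c(Br)c1 | intermediate
11 | (2S,3S)-2,3-dimethyloxirane | C[C@@H]1O[C@H]1C | starting material
12 | (3,5-dimethoxy-2-methylphenyl)lithium | COc1cc(OC)c(C)c([Li])c1 | intermediate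
13 | (2S,3S)-3-(3,5-dimethoxy-2-methylphenyl)butan-2-ol | C[C@H](O)[C@@H](C)c1cc(OC)cc(OC)c1C | intermediate
14 | (2R,3S)-3-(3,5-dimethoxy-2-methylphenyl)butan-2-yl 4-nitrobenzoate | C[C@@H](OC(=O)c1ccc(cc1)[N+](=O)[O-])[C@@H](C)c1cc(OC)cc(OC)c1C | intermediate
15 | (2R,3S)-3-(3,5-dimethoxy-2-methylphenyl)butan-2-ol | C[C@@H](O)[C@@H](C)c1cc(OC)cc(OC)c1C | intermediate
16 | 1,5-dimethoxy-3-[(2S,3R)-3-(methoxymethoxy)butan-2-yl]-2-methylbenzene | C[C@@H](OCOC)[C@@H](C)c1cc(OC)cc(OC)c1C | intermediate
17 | (3R,4S)-6,8-dimethoxy-3,4,5-trimethylisochroman | COc1cc(OC)c(C)c2c1CO[C@H](C)[C@H]2C | intermediate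
18 | [(3R,4S)-6,8-dimethoxy-3,4,5-trimethylisochroman-7-yl]lithium | COc1c([Li])c(OC)c(C)c2c1CO[C@H](C)[C@H]2C | intermediate
19 | (3R,4S)-6,8-dimethoxy-3,4,5-trimethylisochroman-7-carbaldehyde | COc1c(C=O)c(OC)c(C)c2c1CO[C@H](C)[C@H]2C | intermediate
20 | (3R,4S)-6,8-dihydroxy-3,4,5-trimethylisochroman-7-carbaldehyde | Oc1c(C=O)c(O)c(C)c2c1CO[C@H](C)[C@H]2C | intermediate
21 | (3R,4S)-6,8-bis(methoxymethoxy)-3,4,5-trimethylisochroman-7-carbaldehyde | COCOc1c(C=O)c(OCOC)c(C)c2c1CO[C@H](C)[C@H]2C | intermediate
22 | methyl 3-oxopentanoate | CCC(=O)CC(=O)OC | starting material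
23 | methyl 2-{[(3R,4S)-6,8-bis(methoxymethoxy)-3,4,5-trimethylisochroman-7-yl]methylidene}-3-oxopentanoate (E/Z mixture) | CCC(=O)C(=Cc1c(OCOC)c(C)c2c(c1OCOC)CO[C@H](C)[C@H]2C)C(=O)OC | intermediate
24 | methyl 2-{[(3R,4S)-6,8-bis(methoxymethoxy)-3,4,5-trimethylisochroman-7-yl]methyl}-3-oxopentanoate (both C2 epimers) | CCC(=O)C(Cc1c(OCOC)c(C)c2c(c1OCOC)CO[C@H](C)[C@H]2C)C(=O)OC | intermediate
25 | methyl 2-{[(3R,4S)-6,8-bis(methoxymethoxy)-3,4,5-trimethylisochroman-7-yl]methyl}-3-(trimethylsilyloxy)pent-2-enoate | CCC(O[Si](C)(C)C)=C(Cc1c(OCOC)c(C)c2c(c1OCOC)CO[C@H](C)[C@H]2C)C(=O)OC | intermediate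
26 | lithium dienolate of 25 (lithium salt of the ester dienolate, C3–C4 double bond Z) | C/C=C(O[Si](C)(C)C)/C(Cc1c(OCOC)c(C)c2c(c1OCOC)CO[C@H](C)[C@H]2C)=C(OC)O[Li] | intermediate
27 | (3Z)-1-methoxy-1,3-bis(trimethylsilyloxy)penta-1,3-diene bearing the [(3R,4S)-6,8-bis(methoxymethoxy)-3,4,5-trimethylisochroman-7-yl]methyl group at C2 | C/C=C(O[Si](C)(C)C)/C(Cc1c(OCOC)c(C)c2c(c1OCOC)CO[C@H](C)[C@H]2C)=C(OC)O[Si](C)(C)C | intermediate
28 | methyl 5-{[(3R,4S)-6,8-bis(methoxymethoxy)-3,4,5-trimethylisochroman-7-yl]methyl}-2-[(2S,3R)-3-(tert-butyldimethylsilyloxy)butan-2-yl]-6-methoxy-3-methyl-4,6-bis(trimethylsilyloxy)cyclohexa-1,4-diene-1-carboxylate (mixture at ring C3 and C6) | COC(=O)C1=C([C@H](C)[C@@H](C)O[Si](C)(C)C(C)(C)C)C(C)C(O[Si](C)(C)C)=C(Cc2c(OCOC)c(C)c3c(c2OCOC)CO[C@H](C)[C@H]3C)C1(OC)O[Si](C)(C)C | intermediate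
29 | methyl 3-{[(3R,4S)-6,8-bis(methoxymethoxy)-3,4,5-trimethylisochroman-7-yl]methyl}-6-[(2S,3R)-3-(tert-butyldimethylsilyloxy)butan-2-yl]-5-methyl-2,4-bis(trimethylsilyloxy)benzoate | COC(=O)c1c(O[Si](C)(C)C)c(Cc2c(OCOC)c(C)c3c(c2OCOC)CO[C@H](C)[C@H]3C)c(O[Si](C)(C)C)c(C)c1[C@H](C)[C@@H](C)O[Si](C)(C)C(C)(C)C | intermediate
30 | methyl 3-{[(3R,4S)-6,8-bis(methoxymethoxy)-3,4,5-trimethylisochroman-7-yl]methyl}-6-[(2S,3R)-3-(tert-butyldimethylsilyloxy)butan-2-yl]-2,4-dihydroxy-5-methylbenzoate | COC(=O)c1c(O)c(Cc2c(OCOC)c(C)c3c(c2OCOC)CO[C@H](C)[C@H]3C)c(O)c(C)c1[C@H](C)[C@@H](C)O[Si](C)(C)C(C)(C)C | intermediate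
31 | methyl 3-{[(3R,4S)-6,8-bis(methoxymethoxy)-3,4,5-trimethylisochroman-7-yl]methyl}-6-[(2S,3R)-3-(tert-butyldimethylsilyloxy)butan-2-yl]-2,4-bis(methoxymethoxy)-5-methylbenzoate | COC(=O)c1c(OCOC)c(Cc2c(OCOC)c(C)c3c(c2OCOC)CO[C@H](C)[C@H]3C)c(OCOC)c(C)c1[C@H](C)[C@@H](C)O[Si](C)(C)C(C)(C)C | intermediate
32 | methyl 3-{[(3R,4S)-6,8-bis(methoxymethoxy)-3,4,5-trimethylisochroman-7-yl]methyl}-6-[(2S,3R)-3-hydroxybutan-2-yl]-2,4-bis(methoxymethoxy)-5-methylbenzoate | COC(=O)c1c(OCOC)c(Cc2c(OCOC)c(C)c3c(c2OCOC)CO[C@H](C)[C@H]3C)c(OCOC)c(C)c1[C@H](C)[C@@H](C)O | intermediate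
33 | (3R,4S)-7-{[(3R,4S)-6,8-bis(methoxymethoxy)-3,4,5-trimethylisochroman-7-yl]methyl}-6,8-bis(methoxymethoxy)-3,4,5-trimethylisochroman-1-one | COCOc1c(Cc2c(OCOC)c(C)c3c(c2OCOC)CO[C@H](C)[C@H]3C)c(OCOC)c(C)c2c1C(=O)O[C@H](C)[C@H]2C | intermediate
34 | (3R,4S)-7-{[(3R,4S)-6,8-bis(methoxymethoxy)-3,4,5-trimethylisochroman-7-yl]methyl}-6,8-bis(methoxymethoxy)-3,4,5-trimethylisochroman-1-ol (both C1 epimers) | COCOc1c(Cc2c(OCOC)c(C)c3c(c2OCOC)CO[C@H](C)[C@H]3C)c(OCOC)c(C)c2c1C(O)O[C@H](C)[C@H]2C | intermediate
35 | dicitrinone I, (3R,4S)-7-{[(3R,4S)-6,8-dihydroxy-3,4,5-trimethylisochroman-7-yl]methyl}-6-hydroxy-3,4,5-trimethyl-3,4-dihydro-8H-isochromen-8-one | CC1=C2C(=CO[C@H](C)[C@H]2C)C(=O)C(Cc2c(O)c(C)c3c(c2O)CO[C@H](C)[C@H]3C)=C1O | target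

## Step count and least certain steps

Total: 20 steps. Longest linear sequence: 15 steps (9 → 35, steps 6–20). The ynoate branch (steps 1–5) joins at step 16.

**Step 16 (key step).** Both new bonds are made at substituted carbons beside bulky groups, so the cycloaddition may be slow. During long heating the silyl ketene acetal can rearrange (oxygen-to-carbon silyl shift) or be protodesilylated, so that diene is consumed faster than the ring forms. Within the step, a neat or high-pressure run is the first remedy.

The fallback separates benzannulation from bridge formation. It sets out from 22, 8 and 20 and returns at 31.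
- Keto ester 22 is silylated twice (Me3SiCl/Et3N, then LiN(i-Pr)2/Me3SiCl) through methyl 3-(trimethylsilyloxy)pent-2-enoate F1 to 1-methoxy-1,3-bis(trimethylsilyloxy)penta-1,3-diene F2.
- Diene F2, which lacks the C2 substituent, undergoes the same cycloaddition–aromatisation with 8 in its well-precedented form to give methyl 6-[(2S,3R)-3-(tert-butyldimethylsilyloxy)butan-2-yl]-2,4-dihydroxy-5-methylbenzoate F3.
- Aldehyde 20 is reduced with NaBH4 to (3R,4S)-7-(hydroxymethyl)-3,4,5-trimethylisochroman-6,8-diol F4.
- On gentle heating F4 loses water to an ortho-quinone methide, which is captured by the only free and doubly activated ring carbon of F3. This gives the diarylmethane methyl 6-[(2S,3R)-3-(tert-butyldimethylsilyloxy)butan-2-yl]-3-{[(3R,4S)-6,8-dihydroxy-3,4,5-trimethylisochroman-7-yl]methyl}-2,4-dihydroxy-5-methylbenzoate F5.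
- Fourfold methoxymethylation (NaH, MeOCH2Cl) then gives 31.

**Step 13.** Condensation of the doubly ortho-substituted aldehyde may stall or revert. A second keto ester may also add to the alkylidene before hydride transfer. Fallback from 21, returning at 24: reduction with NaBH4 gives [(3R,4S)-6,8-bis(methoxymethoxy)-3,4,5-trimethylisochroman-7-yl]methanol F6. Appel bromination (CBr4, PPh3) gives (3R,4S)-7-(bromomethyl)-6,8-bis(methoxymethoxy)-3,4,5-trimethylisochroman F7, which is used at once to alkylate the sodium enolate of 22 (NaH, THF, 0 °C), giving 24.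

**Step 11.** The Lewis acid may open the benzylic ring ether, or cleavage may stop after the first ether. Fallback from 17, returning at 21, changes the order and the mechanism of dealkylation. Nucleophilic demethylation with NaSEt in DMF at 140 °C gives (3R,4S)-3,4,5-trimethylisochroman-6,8-diol F8. Methoxymethylation (NaH, MeOCH2Cl) gives (3R,4S)-6,8-bis(methoxymethoxy)-3,4,5-trimethylisochroman F9. Lithiation between the two MOM ethers (n-BuLi, TMEDA) and quenching with DMF gives 21.

**Step 19.** The aluminium hemiacetal may collapse and be reduced further to the diol, or reduction may stall at the carbonyl flanked by the C8 ether. Fallback from 33, returning at 34: full reduction with LiAlH4 gives the diol (2R,3S)-3-[2-(hydroxymethyl)-3,5-bis(methoxymethoxy)-6-methylphenyl]butan-2-ol carrying the isochroman-7-ylmethyl group at ring C4, F10. Selective oxidation of its benzylic alcohol with MnO2 gives the hydroxy aldehyde, which closes to 34.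

**Step 20.** Hydrolysis of the hindered acetals may be incomplete under conditions the quinone methide tolerates, and long exposure invites addition of water, chloride or formaldehyde-derived species at C1. Fallback from 33, returning at 35, moves deprotection ahead of reduction. HCl in MeOH at 50 °C gives the robust tetraphenol lactone (3R,4S)-7-{[(3R,4S)-6,8-dihydroxy-3,4,5-trimethylisochroman-7-yl]methyl}-6,8-dihydroxy-3,4,5-trimethylisochroman-1-one F11. Excess i-Bu2AlH (–78 → –40 °C) gives the corresponding lactol, (3R,4S)-7-{[(3R,4S)-6,8-dihydroxy-3,4,5-trimethylisochroman-7-yl]methyl}-3,4,5-trimethylisochroman-1,6,8-triol F12, which loses water on mildly acidic work-up to give 35.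

## Further compounds

F1 | step 16 | methyl 3-(trimethylsilyloxy)pent-2-enoate | CCC(O[Si](C)(C)C)=CC(=O)OC
F2 | step 16 | (3Z)-1-methoxy-1,3-bis(trimethylsilyloxy)penta-1,3-diene | C/C=C(O[Si](C)(C)C)/C=C(OC)O[Si](C)(C)C
F3 | step 16 | methyl 6-[(2S,3R)-3-(tert-butyldimethylsilyloxy)butan-2-yl]-2,4-dihydroxy-5-methylbenzoate | COC(=O)c1c(O)cc(O)c(C)c1[C@H](C)[C@@H](C)O[Si](C)(C)C(C)(C)C
F4 | step 16 | (3R,4S)-7-(hydroxymethyl)-3,4,5-trimethylisochroman-6,8-diol | OCc1c(O)c(C)c2c(c1O)CO[C@H](C)[C@H]2C
F5 | step 16 | methyl 6-[(2S,3R)-3-(tert-butyldimethylsilyloxy)butan-2-yl]-3-{[(3R,4S)-6,8-dihydroxy-3,4,5-trimethylisochroman-7-yl]methyl}-2,4-dihydroxy-5-methylbenzoate | COC(=O)c1c(O)c(Cc2c(O)c(C)c3c(c2O)CO[C@H](C)[C@H]3C)c(O)c(C)c1[C@H](C)[C@@H](C)O[Si](C)(C)C(C)(C)C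
F6 | step 13 | [(3R,4S)-6,8-bis(methoxymethoxy)-3,4,5-trimethylisochroman-7-yl]methanol | OCc1c(OCOC)c(C)c2c(c1OCOC)CO[C@H](C)[C@H]2C
F7 | step 13 | (3R,4S)-7-(bromomethyl)-6,8-bis(methoxymethoxy)-3,4,5-trimethylisochroman | BrCc1c(OCOC)c(C)c2c(c1OCOC)CO[C@H](C)[C@H]2C
F8 | step 11 | (3R,4S)-3,4,5-trimethylisochroman-6,8-diol | Oc1cc(O)c(C)c2c1CO[C@H](C)[C@H]2C
F9 | step 11 | (3R,4S)-6,8-bis(methoxymethoxy)-3,4,5-trimethylisochroman | COCOc1cc(OCOC)c(C)c2c1CO[C@H](C)[C@H]2C
F10 | step 19 | (2R,3S)-3-[4-{[(3R,4S)-6,8-bis(methoxymethoxy)-3,4,5-trimethylisochroman-7-yl]methyl}-2-(hydroxymethyl)-3,5-bis(methoxymethoxy)-6-methylphenyl]butan-2-ol | C(c1c(OCOC)c(C)c([C@H](C)[C@@H](C)O)c(CO)c1OCOC)c1c(OCOC)c(C)c2c(c1OCOC)CO[C@H](C)[C@H]2C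
F11 | step 20 | (3R,4S)-7-{[(3R,4S)-6,8-dihydroxy-3,4,5-trimethylisochroman-7-yl]methyl}-6,8-dihydroxy-3,4,5-trimethylisochroman-1-one | C(c1c(O)c(C)c2c(c1O)C(=O)O[C@H](C)[C@H]2C)c1c(O)c(C)c2c(c1O)CO[C@H](C)[C@H]2C
F12 | step 20 | (3R,4S)-7-{[(3R,4S)-6,8-dihydroxy-3,4,5-trimethylisochroman-7-yl]methyl}-3,4,5-trimethylisochroman-1,6,8-triol (both C1 epimers) | C(c1c(O)c(C)c2c(c1O)C(O)O[C@H](C)[C@H]2C)c1c(O)c(C)c2c(c1O)CO[C@H](C)[C@H]2C
A1 | alternative 1 | bis{2,6-dimethoxy-3-methyl-4-[(2R,3R)-3-(4,4,5,5-tetramethyl-1,3,2-dioxaborolan-2-yl)butan-2-yl]phenyl}methane | COc1cc([C@H](C)[C@@H](C)B2OC(C)(C)C(C)(C)O2)c(C)c(OC)c1Cc1c(OC)cc([C@H](C)[C@@H](C)B2OC(C)(C)C(C)(C)O2)c(C)c1OC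
A2 | alternative 1 | bis{2,6-dimethoxy-3-methyl-4-[(1S)-1-(4,4,5,5-tetramethyl-1,3,2-dioxaborolan-2-yl)ethyl]phenyl}methane | COc1cc([C@H](C)B2OC(C)(C)C(C)(C)O2)c(C)c(OC)c1Cc1c(OC)cc([C@H](C)B2OC(C)(C)C(C)(C)O2)c(C)c1OC
A3 | alternative 2 | 7,7'-methylenebis[(3R,4S)-3,4,5-trimethylisochroman-6,8-diol] | C(c1c(O)c(C)c2c(c1O)CO[C@H](C)[C@H]2C)c1c(O)c(C)c2c(c1O)CO[C@H](C)[C@H]2C
A4 | alternative 2 | 2,2'-methylenebis{5-[(2S,3R)-3-hydroxybutan-2-yl]-4-methylbenzene-1,3-diol} | C(c1c(O)c(C)c(cc1O)[C@H](C)[C@@H](C)O)c1c(O)c(C)c(cc1O)[C@H](C)[C@@H](C)O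
A5 | alternative 3 | (3S,3'S)-3,3'-[methylenebis(3,5-dimethoxy-2-methylbenzene-4,1-diyl)]bis(butan-2-one) | COc1cc([C@H](C)C(C)=O)c(C)c(OC)c1Cc1c(OC)cc([C@H](C)C(C)=O)c(C)c1OC
A6 | alternative 3 | [methylenebis(3,5-dimethoxy-2-methylbenzene-4,1-diyl)]bis(bromozinc) | COc1cc([Zn]Br)c(C)c(OC)c1Cc1c(OC)cc([Zn]Br)c(C)c1OC
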